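Late in the earlier runs the readings stop moving: oak's X reads 33.7% at 2.00 min and 33.3% at 12.0 min, a difference inside the scatter of 1 percentage point.

| setting | oak | birch | larch | flask |
|---|---|---|---|---|
| Q | 0.50 mM | 0.50 mM | 0.75 mM | 0.50 mM |
| D | 0.17 mM | 0.38 mM | 0.25 mM | 0.250 mM |
| remark | run made earlier | run made earlier | run made earlier |  |
| time |  |  |  | 15 min |

- oak (time / min: Q / %, X / %): 1.00: 67.2, 33.4; 2.00: 66.2, 33.7; 5.00: 65.7, 34.6; 12.0: 65.1, 33.3
- birch (time / min: Q / %, X / %): 3.00: 24.0, 76.5; 6.00: 26.1, 74.3; 10.0: 23.0, 77.3; 12.0: 24.5, 76.7
- larch (time / min: Q / %, X / %): 1.00: 68.3, 32.4; 2.00: 65.4, 33.9; 5.00: 66.0, 32.6; 12.0: 64.9, 32.5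

(each reading ± 1 percentage point)

* the state of affairs at 15 min: stopped, and by what, or still going (it is still moving / forward and back rates have come level / all of Q has reacted / D has run out first)
* share of the Q used up at 15 min
* X at 15 min, in percent of the Q charged

- the reaction counts as stopped when no species that holds the Q changes by six tenths of a point or more over the second half of the time

Let us read the last X of each run against the D charged as a fraction of the Q charged. Oak has the fraction 34.0% and reads 33.3%. Birch has 76.0% and reads 76.7%. Larch has 33.3% and reads 32.5%. From oak to birch, Q stays and D goes up, and X climbs with the fraction. From oak to larch, both charges go up, the fraction barely moves, and neither does X. So the plateau follows the fraction, as it should if one Q and one D give one X and D is the limiting reagent.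

For the flask, our ceiling, the D charged over the Q charged, is 50.0%. Will the flask get there in time? Oak, with the same Q and less D, already reads 33.4% at 1.00 min, and the flask has far longer than that. So we expect it to be flat by 15 min, with X at the ceiling and the same share of Q used.

The forecast agrees: D has run out first, conversion 50%, X 50%, on the ground that “The reaction is fast and stops because D is used up”.

The outcome of the flask reads: D has run out first, with conversion 50.0% and X 50.0%, and 0.00983% of its D remains at 15.0 min, less than the 50% of its Q.

    Q + D → X, rate k1*[Q]*[D]^1.5 (k = 55700 /M^1.5/s)

Now take a neighbouring flask charged with 1.2 mM of Q, its D and time as in the flask. D is again the smaller charge, so the ceiling, still the D charged over the Q charged, comes down from 50.0% in the flask to 20.8% in this neighbour. At 15.0 min that neighbour holds 0% of its D and 79.2% of its Q, with X at 20.8%.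

The earlier runs and the new flask stem from a simulated flask for an exercise.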